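**Plan**

1. Retrosynthesis: the quinone methide comes from the C12 phenol by ortho-oxidation (C11–O) and tautomerization. The C23–O and C7–H bonds come from hydroboration of an indene, C7=C23 and C23–C25 from a one-carbon alkylidene carbene on the C7 ketone, and C14–C25 from a Suzuki coupling with a sabinene-derived boronate.
2. The abietane ketone is then cut at C1–C2 and C5–C10 in one operation (rings A and B together), and further at C5–Br (hydrobromination), C6–C7 (acetylide plus phthalide) and C7–C8 (carboxylation).
3. Forward order: ring C is bought, the chain is joined (steps 1–7), ring B then ring A close in step 8, the thujane is attached at C14, the spiro five-membered ring closes in step 17, and the quinone methide is unveiled last.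
4. Enabling feature: C10 is a quaternary benzylic carbon carrying aryl C9, methyl C20 and methylene C1, so it can be written as an isopropenyl group on C9. C5 is β to the C7 carbonyl, so it can be a β-bromoenone carbon. Carbometalation of the isopropenyl group at C10 by a C5 vinylnickel closes ring B and leaves a C1–Ni bond with no β-hydrogen, which is then joined to C2 to close ring A.
5. Stereochemistry: C10 from the chiral nickel ligand; C5 from hydrogenation anti to the C10 methyl; the thujane bridgeheads from (+)-sabinene; spiro C25 from hydrogenation anti to the cyclopropane CH2 followed by C–H insertion with retention; C23 from reagent-controlled hydroboration; C7 is a temporary stereocenter that is erased.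

Key step: step 8

Remark: abietane numbers (C1–C20) are used for the diterpene part; C23 is the carbinol carbon, C25 the spiro carbon, C26 and C27 the thujane CH2 groups, C28 and C33 the cyclopropane bridgeheads, C32 the cyclopropane CH2.

Assumption: (+)-sabinene is the (1R,5R) enantiomer, which maps onto the thujane part of the target; the enantiomer of the nickel ligand is chosen after a first run so that 14 is formed; the enantiomer of the borane named below is the one expected to give the stated sense, and the antipode would be taken if a first run showed the opposite.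

**Route**

Step 1
Reactants: 1 methyl 4-isopropyl-3,5-dimethoxybenzoate
Product: 2 2-(4-isopropyl-3,5-dimethoxyphenyl)propan-2-ol
Conditions: MeMgBr (3 equiv), THF, 0 °C to rt; aq. NH4Cl
Reagents that add atoms: methylmagnesium bromide, C[Mg]Br
Why: Double Grignard addition to the ester gives the tertiary benzylic carbinol whose carbinol carbon is the later C10 and whose methyls are C1 and C20.

Step 2
Reactants: 2 2-(4-isopropyl-3,5-dimethoxyphenyl)propan-2-ol
Product: 5 6-isopropyl-5,7-dimethoxy-3,3-dimethyl-2-benzofuran-1(3H)-one, via dilithiated carbinol 3 (not isolated), via hydroxy acid 4 (not isolated)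
Conditions: nBuLi (2.3 equiv), TMEDA, Et2O, 0 °C to rt; CO2, −78 °C to rt; 2 M HCl, rt
Reagents that add atoms: carbon dioxide, O=C=O
Why: The lithium alkoxide and the neighbouring methoxy group direct ortho-lithiation to the ring carbon between them (directed ortho metalation; the two such positions are equivalent by symmetry), and carboxylation with acid-promoted lactonization places C7 on C8 next to the later C14 oxygen.

Step 3
Reactants: 6 3,3-dimethyloxolan-2-one
Product: 8 3,3-dimethylpent-4-yn-1-ol, via lactol 7 (not isolated)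
Conditions: iBu2AlH (1.1 equiv), CH2Cl2, −78 °C; then MeOH, K2CO3, dimethyl (1-diazo-2-oxopropyl)phosphonate, −78 °C to rt
Reagents that add atoms: dimethyl (1-diazo-2-oxopropyl)phosphonate, CC(=O)C(=[N+]=[N-])P(=O)(OC)OC
Why: Partial reduction gives the lactol, whose open hydroxy aldehyde undergoes Seyferth–Gilbert homologation with the Ohira–Bestmann reagent in the same flask, so the lactone carbonyl carbon becomes C5 of a terminal alkyne next to the gem-dimethyl carbon C4.

Step 4
Reactants: 8 3,3-dimethylpent-4-yn-1-ol
Product: 9 5-bromo-3,3-dimethylpent-1-yne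
Conditions: CBr4, PPh3, CH2Cl2, 0 °C
Reagents that add atoms: carbon tetrabromide, BrC(Br)(Br)Br
Why: The Appel reaction converts the primary alcohol (C2) into the bromide under neutral conditions that leave the terminal alkyne untouched.

Step 5
Reactants: 9 5-bromo-3,3-dimethylpent-1-yne; 5 6-isopropyl-5,7-dimethoxy-3,3-dimethyl-2-benzofuran-1(3H)-one
Product: 11 1-(5-bromo-3,3-dimethylpent-1-yn-1-yl)-6-isopropyl-5,7-dimethoxy-3,3-dimethyl-1,3-dihydro-2-benzofuran-1-ol (lactol form of the hydroxy ynone), via lithium acetylide 10 (not isolated)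
Conditions: 9, nBuLi (1.0 equiv), THF, −78 °C; then 5, −78 to −40 °C; aq. NH4Cl
Reagents that add atoms: none
Why: The lithium acetylide adds once to the lactone carbonyl (the tetrahedral lithium hemiketalate resists a second addition at low temperature), joining C6 to C7, while the primary bromide is inert to the acetylide at −78 °C.

Step 6
Reactants: 11 lactol from step 5
Product: 12 6-bromo-1-[3-isopropyl-2,4-dimethoxy-6-(prop-1-en-2-yl)phenyl]-4,4-dimethylhex-2-yn-1-one
Conditions: TsOH·H2O (5 mol %), toluene, 80 °C, Dean–Stark trap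
Reagents that add atoms: none
Why: The lactol is in ring–chain equilibrium with the hydroxy ynone, and acid-catalysed E1 dehydration of the tertiary benzylic alcohol with removal of water drives it to the isopropenyl ynone (C10=C1).

Step 7
Reactants: 12 isopropenyl ynone
Product: 13 (2Z)-3,6-dibromo-1-[3-isopropyl-2,4-dimethoxy-6-(prop-1-en-2-yl)phenyl]-4,4-dimethylhex-2-en-1-one
Conditions: LiBr (1.5 equiv), AcOH (2 equiv), MeCN, 40 °C
Reagents that add atoms: lithium bromide, [Li+].[Br-]
Why: Conjugate hydrobromination of the ynone (anti addition of bromide and a proton) puts bromine on C5 cis to the C7 carbonyl; this Z isomer is also the more stable one because the tert-alkyl group avoids the aroyl group.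

Step 8
Reactants: 13 (Z)-β-bromoenone
Product: 14 (10S)-12,14-dimethoxyabieta-5,8,11,13-tetraen-7-one
Conditions: NiBr2(dme) (10 mol %), 4-tert-butyl-2-(pyridin-2-yl)-4,5-dihydrooxazole (12 mol %, enantiomer giving 10S), Mn powder (3 equiv), N,N-dimethylacetamide, 25 °C
Reagents that add atoms: none
Why: Proposed new method: zerovalent nickel inserts into the C5–Br bond of the β-bromoenone, the vinylnickel adds 6-exo-trig to the isopropenyl group at its inner carbon C10 (ring B, C5–C10 bond), and the resulting neopentyl C1–Ni species, after reduction by manganese, abstracts the bromine atom of C2, recombines with the C2 radical and closes ring A by C(sp3)–C(sp3) reductive elimination from trivalent nickel (C1–C2 bond). The closest known reaction type is the nickel-catalysed enantioselective reductive aryl-alkylation (1,2-dicarbofunctionalization) of tethered 1,1-disubstituted alkenes with alkyl bromides, here run with a vinyl bromide, a six-membered first ring and a tethered alkyl bromide. Ring B closes by exo migratory insertion and ring A by reductive elimination from a seven-membered nickelacycle. The only new stereocenter, C10, is set in the migratory insertion by the chiral pyridine–oxazoline ligand, which selects the face of the isopropenyl group; no other stereocenter is present. The step needs addition at C10 and not at C1, and a C1–Ni bond that survives until capture: the Z geometry holds nickel cis to the aroyl group so that only the exo six-membered closure is in reach, and because C10 becomes quaternary the C1–Ni bond has no β-hydrogen. The C2 radical has only 3-exo, 4-exo or 5-endo alkene additions open to it, so it returns to nickel.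

Step 9
Reactants: 14 (10S)-12,14-dimethoxyabieta-5,8,11,13-tetraen-7-one
Product: 15 (5S,10S)-12,14-dimethoxyabieta-8,11,13-trien-7-one
Conditions: H2 (1 atm), Pd/C (10 wt %), EtOAc, rt
Reagents that add atoms: none
Why: Heterogeneous hydrogenation of the enone C5=C6 occurs from the α face, opposite the axial C10 methyl and the axial C4 methyl, which sets C5 (S) and the trans A/B ring fusion.

Step 10
Reactants: 15 (5S,10S)-12,14-dimethoxyabieta-8,11,13-trien-7-one
Product: 16 (5S,10S)-14-hydroxy-12-methoxyabieta-8,11,13-trien-7-one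
Conditions: BCl3 (1.2 equiv), CH2Cl2, −78 to 0 °C; H2O
Reagents that add atoms: none
Why: Boron trichloride chelates between the C7 carbonyl and the peri 14-methoxy oxygen and cleaves only that methyl ether (chelation-controlled demethylation), so the 12-methoxy group is kept.

Step 11
Reactants: 16 (5S,10S)-14-hydroxy-12-methoxyabieta-8,11,13-trien-7-one
Product: 17 (5S,10S)-12-methoxy-7-oxoabieta-8,11,13-trien-14-yl trifluoromethanesulfonate
Conditions: Tf2O (1.3 equiv), pyridine, CH2Cl2, 0 °C to rt
Reagents that add atoms: trifluoromethanesulfonic anhydride, O=S(=O)(OS(=O)(=O)C(F)(F)F)C(F)(F)F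
Why: O-Sulfonylation of the chelated phenol gives the aryl triflate needed for cross-coupling at C14.

Step 12
Reactants: 18 (1R,5R)-(+)-sabinene
Product: 20 sabina ketone, (1S,5R)-5-(propan-2-yl)bicyclo[3.1.0]hexan-2-one, via ozonide 19 (not isolated)
Conditions: O3, CH2Cl2, −78 °C; then Me2S, −78 °C to rt
Reagents that add atoms: ozone, [O-][O+]=O
Why: Ozonolysis with reductive work-up cleaves the exocyclic methylene and leaves both ring-fusion stereocenters untouched.

Step 13
Reactants: 20 sabina ketone
Product: 22 5-(propan-2-yl)bicyclo[3.1.0]hex-2-en-2-yl trifluoromethanesulfonate (ring fusion as in 20), via lithium enolate 21 (not isolated)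
Conditions: LiN(SiMe3)2 (1.1 equiv), THF, −78 °C; PhNTf2, −78 to 0 °C
Reagents that add atoms: N-phenylbis(trifluoromethanesulfonimide), O=S(=O)(N(c1ccccc1)S(=O)(=O)C(F)(F)F)C(F)(F)F
Why: Deprotonation can occur only at the CH2 α to the ketone (the other α carbon is the cyclopropane bridgehead), and O-triflation of the enolate gives the enol triflate.

Step 14
Reactants: 22 enol triflate
Product: 23 2-[5-(propan-2-yl)bicyclo[3.1.0]hex-2-en-2-yl]-4,4,5,5-tetramethyl-1,3,2-dioxaborolane (ring fusion as in 20)
Conditions: B2pin2 (1.1 equiv), PdCl2(PPh3)2 (3 mol %), PPh3 (6 mol %), KOPh (1.5 equiv), toluene, 50 °C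
Reagents that add atoms: bis(pinacolato)diboron, CC1(C)OB(OC1(C)C)B1OC(C)(C)C(C)(C)O1
Why: Miyaura borylation of the alkenyl triflate gives the alkenyl boronate; phenoxide as base keeps the product from coupling with the starting triflate.

Step 15
Reactants: 17 aryl triflate; 23 alkenyl boronate
Product: 24 (5S,10S)-12-methoxy-14-[5-(propan-2-yl)bicyclo[3.1.0]hex-2-en-2-yl]abieta-8,11,13-trien-7-one (ring fusion as in 20)
Conditions: Pd(OAc)2 (5 mol %), SPhos (10 mol %), K3PO4 (3 equiv), THF/H2O, 65 °C
Reagents that add atoms: none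
Why: Suzuki–Miyaura coupling with a bulky electron-rich biarylphosphine joins C14 to the future spiro carbon C25 despite the two ortho substituents.

Step 16
Reactants: 24 coupled ketone
Product: 25 (5S,10S)-12-methoxy-14-[5-(propan-2-yl)bicyclo[3.1.0]hexan-2-yl]abieta-8,11,13-trien-7-one, aryl group cis to the cyclopropane CH2 (C25 R)
Conditions: H2 (3 atm), [Ir(cod)(PCy3)(py)]PF6 (5 mol %), CH2Cl2, rt
Reagents that add atoms: none
Why: Hydrogen is delivered to the trisubstituted alkene from the face away from the cyclopropane CH2, which shields the other face from the adjacent bridgehead, so the new C25–H is anti and the aryl group ends up syn to the cyclopropane CH2; the homogeneous iridium catalyst leaves the cyclopropane and the ketone intact.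

Step 17
Reactants: 25 hydrogenated ketone
Product: 28 (5S,10S,25S)-spiro indene in which C23(H)=C7 and the C23–C25 bond close a five-membered ring on C7, C8 and C14 (12-OMe kept), via diazo alkoxide 26 (not isolated), via diazoalkene 27 (not isolated)
Conditions: Me3SiCHN2 (1.5 equiv), nBuLi (1.4 equiv), THF, −78 °C; then 25, −78 °C to rt
Reagents that add atoms: (trimethylsilyl)diazomethane, C[Si](C)(C)C=[N+]=[N-]
Why: Lithiated (trimethylsilyl)diazomethane adds to the C7 ketone, Peterson-type loss of lithium trimethylsilanolate and then of nitrogen gives the alkylidene carbene C7=C23, and this inserts with retention into the only 1,5-related C–H bond, the tertiary benzylic C25–H (alkylidene carbene 1,5-C–H insertion), so C23 takes the place of that hydrogen anti to the cyclopropane CH2; the competing 1,2-aryl shift is disfavoured because it would give a strained benzocycloheptyne.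

Step 18
Reactants: 28 spiro indene
Product: 30 (23R)-alcohol with 7-H and 23-OH cis on the α face (12-OMe kept), via alkylborane 29 (not isolated)
Conditions: IpcBH2 (from (+)-α-pinene, 2 equiv), THF, −25 to 0 °C; then 3 M NaOH, 30% H2O2, 0 °C to rt
Reagents that add atoms: hydrogen peroxide, OO
Why: Asymmetric hydroboration with monoisopinocampheylborane adds boron to C23 (the less substituted, non-benzylic carbon) and hydrogen to C7 syn from the α face under reagent control, and oxidation with retention gives the (23R)-alcohol; C7 is a temporary stereocenter.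

Step 19
Reactants: 30 (23R)-alcohol
Product: 31 C12 phenol of 30
Conditions: NaSEt (6 equiv), DMF, 130 °C; aq. NH4Cl
Reagents that add atoms: none
Why: Nucleophilic demethylation by ethanethiolate (SN2 at the methyl group) frees the C12 phenol without acid, which spares the cyclopropane and the secondary alcohol.

Step 20
Reactants: 31 phenol
Product: 33 CNP0114174.1 (target), via o-quinone 32 (not isolated)
Conditions: IBX (1.1 equiv), DMF, 0 °C to rt; then silica gel, CH2Cl2, rt
Reagents that add atoms: 2-iodoxybenzoic acid, O=C1OI(=O)(O)c2ccccc12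
Why: The hypervalent iodine reagent delivers oxygen to the free ortho carbon C11 and gives the 11,12-o-quinone, which tautomerizes by loss of the C7 hydrogen to the 11-hydroxy-7,9(11),13-trien-12-one (quinone methide); this erases the temporary C7 stereocenter, and the hindered C23 alcohol should not be oxidized at this temperature.

**Compound list**

1 | methyl 4-isopropyl-3,5-dimethoxybenzoate | COC(=O)c1cc(OC)c(C(C)C)c(OC)c1 | starting material
2 | 2-(4-isopropyl-3,5-dimethoxyphenyl)propan-2-ol | CC(C)c1c(OC)cc(C(C)(C)O)cc1OC | intermediate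
3 | dilithiated carbinol (aryllithium lithium alkoxide; not isolated) | [Li]c1c(OC)c(C(C)C)c(OC)cc1C(C)(C)O[Li] | intermediate
4 | 6-(2-hydroxypropan-2-yl)-3-isopropyl-2,4-dimethoxybenzoic acid (not isolated) | CC(C)c1c(OC)cc(C(C)(C)O)c(C(=O)O)c1OC | intermediate
5 | 6-isopropyl-5,7-dimethoxy-3,3-dimethyl-2-benzofuran-1(3H)-one | CC(C)c1c(OC)cc2c(c1OC)C(=O)OC2(C)C | intermediate
6 | 3,3-dimethyloxolan-2-one (α,α-dimethyl-γ-butyrolactone) | CC1(C)CCOC1=O | starting material
7 | 3,3-dimethyloxolan-2-ol (lactol; not isolated) | CC1(C)CCOC1O | intermediate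
8 | 3,3-dimethylpent-4-yn-1-ol | C#CC(C)(C)CCO | intermediate
9 | 5-bromo-3,3-dimethylpent-1-yne | C#CC(C)(C)CCBr | intermediate
10 | (5-bromo-3,3-dimethylpent-1-yn-1-yl)lithium (not isolated) | [Li]C#CC(C)(C)CCBr | intermediate
11 | 1-(5-bromo-3,3-dimethylpent-1-yn-1-yl)-6-isopropyl-5,7-dimethoxy-3,3-dimethyl-1,3-dihydro-2-benzofuran-1-ol (lactol form of the hydroxy ynone, both hemiketal epimers) | CC(C)c1c(OC)cc2c(c1OC)C(O)(C#CC(C)(C)CCBr)OC2(C)C | intermediate
12 | 6-bromo-1-[3-isopropyl-2,4-dimethoxy-6-(prop-1-en-2-yl)phenyl]-4,4-dimethylhex-2-yn-1-one | C=C(C)c1cc(OC)c(C(C)C)c(OC)c1C(=O)C#CC(C)(C)CCBr | intermediate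
13 | (2Z)-3,6-dibromo-1-[3-isopropyl-2,4-dimethoxy-6-(prop-1-en-2-yl)phenyl]-4,4-dimethylhex-2-en-1-one | C=C(C)c1cc(OC)c(C(C)C)c(OC)c1C(=O)/C=C(\Br)C(C)(C)CCBr | intermediate
14 | (10S)-12,14-dimethoxyabieta-5,8,11,13-tetraen-7-one | CC(C)c1c(OC)cc2c(c1OC)C(=O)C=C1C(C)(C)CCC[C@@]12C | intermediate
15 | (5S,10S)-12,14-dimethoxyabieta-8,11,13-trien-7-one | CC(C)c1c(OC)cc2c(c1OC)C(=O)C[C@H]1C(C)(C)CCC[C@@]12C | intermediate
16 | (5S,10S)-14-hydroxy-12-methoxyabieta-8,11,13-trien-7-one | CC(C)c1c(OC)cc2c(c1O)C(=O)C[C@H]1C(C)(C)CCC[C@@]12C | intermediate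
17 | (5S,10S)-12-methoxy-7-oxoabieta-8,11,13-trien-14-yl trifluoromethanesulfonate | CC(C)c1c(OC)cc2c(c1OS(=O)(=O)C(F)(F)F)C(=O)C[C@H]1C(C)(C)CCC[C@@]12C | intermediate
18 | (1R,5R)-(+)-sabinene, 4-methylidene-1-(propan-2-yl)bicyclo[3.1.0]hexane | C=C1CC[C@]2(C(C)C)C[C@@H]21 | starting material
19 | sabinene secondary ozonide (spiro 1,2,4-trioxolane; not isolated) | C1OOC2(O1)CC[C@]3(C(C)C)C[C@@H]32 | intermediate
20 | sabina ketone, (1S,5R)-5-(propan-2-yl)bicyclo[3.1.0]hexan-2-one | O=C1CC[C@]2(C(C)C)C[C@@H]21 | intermediate
21 | lithium enolate of 20 (C2–OLi, C2=C3; not isolated) | [Li]OC1=CC[C@]2(C(C)C)C[C@@H]21 | intermediate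
22 | 5-(propan-2-yl)bicyclo[3.1.0]hex-2-en-2-yl trifluoromethanesulfonate (ring fusion as in 20) | O=S(=O)(OC1=CC[C@]2(C(C)C)C[C@@H]21)C(F)(F)F | intermediate
23 | 2-[5-(propan-2-yl)bicyclo[3.1.0]hex-2-en-2-yl]-4,4,5,5-tetramethyl-1,3,2-dioxaborolane (ring fusion as in 20) | CC1(C)OB(OC1(C)C)C1=CC[C@]2(C(C)C)C[C@@H]21 | intermediate
24 | (5S,10S)-12-methoxy-14-[5-(propan-2-yl)bicyclo[3.1.0]hex-2-en-2-yl]abieta-8,11,13-trien-7-one | CC(C)c1c(OC)cc2c(c1C1=CC[C@]3(C(C)C)C[C@@H]31)C(=O)C[C@H]1C(C)(C)CCC[C@@]12C | intermediate
25 | (5S,10S)-12-methoxy-14-[5-(propan-2-yl)bicyclo[3.1.0]hexan-2-yl]abieta-8,11,13-trien-7-one, aryl cis to the cyclopropane CH2 (C25 R) | CC(C)c1c(OC)cc2c(c1[C@@H]1CC[C@]3(C(C)C)C[C@@H]31)C(=O)C[C@H]1C(C)(C)CCC[C@@]12C | intermediate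
26 | lithium alkoxide adduct of 25 with lithiated (trimethylsilyl)diazomethane at C7 (not isolated) | CC(C)c1c(OC)cc2c(c1[C@@H]1CC[C@]3(C(C)C)C[C@@H]31)C(O[Li])(C(=[N+]=[N-])[Si](C)(C)C)C[C@H]1C(C)(C)CCC[C@@]12C | intermediate
27 | 7-(diazomethylidene) derivative of 25 (diazoalkene; not isolated) | CC(C)c1c(OC)cc2c(c1[C@@H]1CC[C@]3(C(C)C)C[C@@H]31)C(=C=[N+]=[N-])C[C@H]1C(C)(C)CCC[C@@]12C | intermediate
28 | (5S,10S,25S)-spiro indene: 12-methoxy aromatic ring C, C7=C23(H), C23–C25 bond, spiro thujane on C25 | CC(C)c1c(OC)cc2c3c1[C@]4(C=C3C[C@H]5C(C)(C)CCC[C@@]52C)CC[C@]6(C(C)C)C[C@@H]64 | intermediate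
29 | C23 isopinocampheylborane adduct of 28, boron and 7-H cis on the α face (not isolated) | CC(C)c1c(OC)cc2c3c1[C@]4([C@H](B[C@@H]7C[C@@H]8C[C@H]([C@H]7C)C8(C)C)[C@H]3C[C@H]5C(C)(C)CCC[C@@]52C)CC[C@]6(C(C)C)C[C@@H]64 | intermediate
30 | (5S,10S,23R,25S)-23-hydroxy-12-methoxy compound, 7-H cis to 23-OH (α) | CC(C)c1c(OC)cc2c3c1[C@]4([C@H](O)[C@H]3C[C@H]5C(C)(C)CCC[C@@]52C)CC[C@]6(C(C)C)C[C@@H]64 | intermediate
31 | (5S,10S,23R,25S)-12,23-diol (C12 phenol of 30) | CC(C)c1c(O)cc2c3c1[C@]4([C@H](O)[C@H]3C[C@H]5C(C)(C)CCC[C@@]52C)CC[C@]6(C(C)C)C[C@@H]64 | intermediate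
32 | 11,12-o-quinone of 31 (not isolated) | CC(C)C1=C2C3=C(C(=O)C1=O)[C@@]1(C)CCCC(C)(C)[C@@H]1C[C@@H]3[C@@H](O)[C@]21CC[C@]2(C(C)C)C[C@@H]21 | intermediate
33 | CNP0114174.1: (5S,10S,23R,25S)-11,23-dihydroxy-12-oxo quinone methide (C7=C8, C9=C11, C13=C14) with the spiro thujane on C25 | CC(C)C1=C2C3=C(C[C@H]4C(C)(C)CCC[C@]4(C)C3=C(O)C1=O)[C@@H](O)[C@]21CC[C@]2(C(C)C)C[C@@H]21 | target

**Totals**

Total step count: 20.
Longest linear sequence: 15 steps (steps 1, 2, 5–11, 15–20, from 1; the same length from 6 through steps 3–11 and 15–20).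

**Steps most likely to fail, and fallbacks**

Step 8 (Proposed new method). What may go wrong: reduction of the vinylnickel or of the neopentyl alkylnickel (protodehalogenation) before the second C–C bond forms, or activation and loss of the alkyl bromide before ring B has closed. The fallback uses known chemistry, sets out from 13 and comes back at 14. An asymmetric Heck cyclization under carbon monoxide (Pd(OAc)2, BINAP enantiomer chosen for 10S, Et3N, CO 1 atm, MeOH/DMF, 60 °C) would close ring B at C10 and trap the neopentyl alkylpalladium as methyl 2-[(S)-3-(4-bromo-2-methylbutan-2-yl)-7-isopropyl-6,8-dimethoxy-1-methyl-4-oxo-1,4-dihydronaphthalen-1-yl]acetate F1 (domino Heck–alkoxycarbonylation). KN(SiMe3)2 in THF at −78 °C would close ring A by intramolecular alkylation of the ester enolate (C1) with the C2 bromide and give the 1-methoxycarbonyl derivative of 14 F2. LiOH in THF/H2O would give the 1-carboxylic acid of 14 F3. Barton decarboxylation (N-hydroxypyridine-2-thione ester, tBuSH, hν) would remove the extra carbon and return 14.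

Step 17. What may go wrong: 1,2-aryl shift of the alkylidene carbene with ring expansion, or enolization of the hindered C7 ketone in place of addition. The fallback sets out from 24 and comes back at 30, so that steps 16–18 are bypassed. KN(SiMe3)2 and PhNTf2 (THF, −78 °C) would give the C6=C7 enol triflate of 24 F4. A carbonylative Heck cyclization (Pd(OAc)2, dppp, Et3N, CO 1 atm, MeCN, 70 °C) would follow, in which the acylpalladium adds 5-exo to C25=C26 from the face anti to the cyclopropane CH2 and β-hydride elimination follows; it would give the spiro dienone with the C23 carbonyl, C6=C7 and C26=C27 F5, with the same (S) spiro centre. Corey–Bakshi–Shibata reduction (oxazaborolidine enantiomer chosen for 23R, catecholborane, toluene, −40 °C) would give the (23R) allylic alcohol F6. Hydroxyl-directed hydrogenation (H2, [Ir(cod)(PCy3)(py)]PF6, CH2Cl2) would reduce C6=C7 and C26=C27 and return 30.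

Step 18. What may go wrong: poor facial selectivity if reagent and substrate preferences oppose each other, or slow hydroboration beside the quaternary spiro carbon. The fallback sets out from 28 and comes back at 30. Shi epoxidation (fructose-derived ketone catalyst, Oxone (KHSO5·0.5KHSO4·0.5K2SO4), K2CO3, MeCN/dimethoxymethane/H2O, 0 °C) would give the α-epoxide of the C7=C23 bond F7 under catalyst control. Hydrogenolysis of the benzylic C7–O bond over Raney Ni (H2, EtOH, rt), which is known to proceed with retention at the benzylic carbon, would return 30.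

Further compounds
F1 | step 8 | methyl 2-[(S)-3-(4-bromo-2-methylbutan-2-yl)-7-isopropyl-6,8-dimethoxy-1-methyl-4-oxo-1,4-dihydronaphthalen-1-yl]acetate | CC(C)c1c(OC)cc2c(c1OC)C(=O)C=C(C(C)(C)CCBr)[C@]2(C)CC(=O)OC
F2 | step 8 | methyl (10S)-12,14-dimethoxy-7-oxoabieta-5,8,11,13-tetraene-1-carboxylate (both C1 epimers) | CC(C)c1c(OC)cc2c(c1OC)C(=O)C=C1C(C)(C)CCC(C(=O)OC)[C@@]12C
F3 | step 8 | (10S)-12,14-dimethoxy-7-oxoabieta-5,8,11,13-tetraene-1-carboxylic acid (both C1 epimers) | CC(C)c1c(OC)cc2c(c1OC)C(=O)C=C1C(C)(C)CCC(C(=O)O)[C@@]12C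
F4 | step 17 | C6=C7 enol triflate of 24 | CC(C)c1c(OC)cc2c(c1C1=CC[C@]3(C(C)C)C[C@@H]31)C(OS(=O)(=O)C(F)(F)F)=C[C@H]1C(C)(C)CCC[C@@]12C
F5 | step 17 | spiro dienone with C23 carbonyl, C6=C7 and C26=C27 | CC(C)c1c(OC)cc2c3c1[C@]4(C(=O)C3=C[C@H]5C(C)(C)CCC[C@@]52C)C=C[C@]6(C(C)C)C[C@@H]64
F6 | step 17 | (23R) allylic alcohol with C6=C7 and C26=C27 | CC(C)c1c(OC)cc2c3c1[C@]4([C@H](O)C3=C[C@H]5C(C)(C)CCC[C@@]52C)C=C[C@]6(C(C)C)C[C@@H]64
F7 | step 18 | α-epoxide of the C7=C23 bond of 28 | CC(C)c1c(OC)cc2c3c1[C@]4([C@@H]7O[C@]37C[C@H]5C(C)(C)CCC[C@@]52C)CC[C@]6(C(C)C)C[C@@H]64
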